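Ring B is disconnected at C1–C2 and C5–C6 into ethoxyacetylene and a 3-ethoxy-4,4-dimethylcyclobutenone that already carries ring A through the bridge methylene on its C2. Heating the two runs a vinylketene annulation that builds ring B with its 1,3,5-oxygen pattern in one operation. Because C4 of ring B is the quaternary CMe2 carbon, flanked by oxygenated C3 and C5, the six-electron closure cannot go on to a phenol and stops at the cyclohexa-2,4-dienone, the oxidation level of the target. The precursor comes from the benzylic bromide of dibenzyl-protected ring A by alkynylation to an ynol ether and [2+2] addition of dimethylketene.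

Key step: step 9

Assumption: the target has no stereocentre and is drawn as the enol tautomer of its SMILES; ring B is numbered C1 (ketone), C2 (bridge-bearing), C3 and C5 (oxygenated), C4 (CMe2), C6 (acetyl-bearing).

Abbreviation: ArCH2 = [2,4-bis(benzyloxy)-3-butanoyl-6-methoxy-5-methylphenyl]methyl, the bridge carbon attached to dibenzyl-protected ring A.

Step 1
Reactants: 1 2-methylphloroglucinol; 2 butyryl chloride
Product: 3 1-(2,4,6-trihydroxy-3-methylphenyl)butan-1-one
Conditions: AlCl3 (4 equiv), PhNO2/CH2Cl2, 0 °C to rt; ice/aq. HCl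
Reagents that add atoms: none
Why: Friedel–Crafts C-acylation of a phloroglucinol, in which the two free ring positions of 1 are equivalent and the first acyl group deactivates the ring against a second acylation.

Step 2
Reactants: 3 1-(2,4,6-trihydroxy-3-methylphenyl)butan-1-one
Product: 4 1-(2,6-dihydroxy-4-methoxy-3-methylphenyl)butan-1-one
Conditions: Me2SO4 (1.0 equiv), K2CO3 (1.0 equiv), acetone, rt
Reagents that add atoms: dimethyl sulfate, COS(=O)(=O)OC
Why: Williamson O-methylation with one equivalent of base and of a hard electrophile should go to the hydroxyl para to the ketone, which is the most acidic and is never held in the chelate with the carbonyl group.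

Step 3
Reactants: 4 1-(2,6-dihydroxy-4-methoxy-3-methylphenyl)butan-1-one; 5 benzyl bromide
Product: 7 1-[2,6-bis(benzyloxy)-4-methoxy-3-methylphenyl]butan-1-one, via mono-benzyl ether 6 (not isolated)
Conditions: 5 (2.4 equiv), K2CO3 (3 equiv), Bu4NI (cat.), DMF, 60 °C
Reagents that add atoms: none
Why: Williamson etherification in warm DMF breaks the hydrogen-bonded chelates so that both ortho hydroxyls are benzylated, and the dipolar aprotic medium favours O- over C-benzylation at the free ring carbon.

Step 4
Reactants: 7 1-[2,6-bis(benzyloxy)-4-methoxy-3-methylphenyl]butan-1-one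
Product: 9 2,4-bis(benzyloxy)-3-butanoyl-6-methoxy-5-methylbenzaldehyde, via iminium chloride 8 (not isolated)
Conditions: POCl3 (1.5 equiv), DMF, 0 °C to rt; then H2O, rt
Reagents that add atoms: N,N-dimethylformamide, CN(C)C=O; water, O
Why: Vilsmeier–Haack formylation at the only free ring carbon, which lies ortho or para to three alkoxy groups, while the twisted di-ortho-substituted ketone deactivates little and benzyl ethers are inert to the chloroiminium reagent (acidic halomethylation would not spare them).

Step 5
Reactants: 9 2,4-bis(benzyloxy)-3-butanoyl-6-methoxy-5-methylbenzaldehyde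
Product: 10 1-[2,6-bis(benzyloxy)-3-(hydroxymethyl)-4-methoxy-5-methylphenyl]butan-1-one
Conditions: NaBH4 (0.5 equiv), THF/MeOH, 0 °C
Reagents that add atoms: none
Why: Chemoselective borohydride reduction, the aldehyde being reduced much faster than the hindered aryl ketone flanked by two benzyloxy groups.

Step 6
Reactants: 10 1-[2,6-bis(benzyloxy)-3-(hydroxymethyl)-4-methoxy-5-methylphenyl]butan-1-one
Product: 11 1-[2,6-bis(benzyloxy)-3-(bromomethyl)-4-methoxy-5-methylphenyl]butan-1-one
Conditions: CBr4, PPh3, CH2Cl2, 0 °C; used at once without chromatography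
Reagents that add atoms: carbon tetrabromide, BrC(Br)(Br)Br
Why: Appel bromination converts the primary benzylic alcohol under neutral conditions, avoiding acid that would ionise this very electron-rich benzylic position or attack the benzyl ethers.

Step 7
Reactants: 11 1-[2,6-bis(benzyloxy)-3-(bromomethyl)-4-methoxy-5-methylphenyl]butan-1-one; 12 ethoxyacetylene
Product: 15 1-[2,6-bis(benzyloxy)-3-(3-ethoxyprop-2-yn-1-yl)-4-methoxy-5-methylphenyl]butan-1-one, via lithium ethoxyacetylide 13 (not isolated), via ethoxyethynylzinc bromide 14 (not isolated)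
Conditions: 12, n-BuLi, THF, −78 °C; ZnBr2, −78 to 0 °C; then 11, PdCl2(DPEphos) (3 mol%; DPEphos = bis[2-(diphenylphosphino)phenyl] ether), THF, rt; work-up on Et3N-deactivated silica
Reagents that add atoms: none
Why: Negishi coupling of an alkynylzinc halide with a benzylic bromide; the zinc acetylide is too weakly basic and nucleophilic to add to or enolise the butyryl ketone, which a lithium acetylide would endanger, or to isomerise the product to an allenyl ether.

Step 8
Reactants: 15 1-[2,6-bis(benzyloxy)-3-(3-ethoxyprop-2-yn-1-yl)-4-methoxy-5-methylphenyl]butan-1-one; 16 isobutyryl chloride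
Product: 18 2-(ArCH2)-3-ethoxy-4,4-dimethylcyclobut-2-en-1-one, via dimethylketene 17 (not isolated)
Conditions: 16 (slow addition, 2.5 equiv), Et3N (3 equiv), toluene, 50 °C
Reagents that add atoms: none
Why: Ketene–alkyne [2+2] cycloaddition in which the nucleophilic carbon of the ynol ether (the one bearing ArCH2) attacks the carbonyl carbon of dimethylketene, so the ethoxy carbon ends next to CMe2 and one regioisomeric 3-ethoxycyclobutenone should form.

Step 9
Reactants: 18 2-(ArCH2)-3-ethoxy-4,4-dimethylcyclobut-2-en-1-one; 12 ethoxyacetylene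
Product: 22 4-(ArCH2)-3,5-diethoxy-6,6-dimethylcyclohexa-2,4-dien-1-one (ring B as bis(ethyl enol ether); ring A as dibenzyl ether), via vinylketene 19 (not isolated), via 4-vinylcyclobutenone 20 (not isolated), via dienylketene 21 (not isolated)
Conditions: 12 (4 equiv), toluene, 90 °C, sealed tube
Reagents that add atoms: none
Why: Thermal 4-pi electrocyclic opening of 18 breaks the future C4–C5 bond and gives vinylketene 19, whose ketene C=C adds ethoxyacetylene by [2+2] cycloaddition to the 4-vinylcyclobutenone 20, and a second 4-pi opening then gives dienylketene 21. Ring B closes by thermally allowed disrotatory 6-pi electrocyclisation of 21, the ketene carbon (C5) bonding to the CMe2 terminus (C4), so the net new skeletal bonds are C5–C6 and C1–C2. The closest known reaction type is the Danheiser annulation of cyclobutenones with alkoxyalkynes, in the variant where a 4,4-disubstituted cyclobutenone cannot tautomerise to a phenol and should end at the 6,6-disubstituted cyclohexa-2,4-dienone. No stereocentre results, since 20 is racemic and its quaternary centre is lost on ring opening. The selectivity needed is the regiochemistry of the ketene–alkyne [2+2]: the oxygen lone pair makes the unsubstituted carbon of ethoxyacetylene the nucleophilic one, so it bonds to the ketene carbonyl carbon and the ethoxy-bearing carbon ends on the bridge-bearing C2, which sets the 1,3,5-oxygen pattern. The excess of alkyne should intercept 19 before it dimerises or undergoes a 1,5-hydrogen shift from a methyl group, and the fully substituted, aprotic ring A is a spectator.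

Step 10
Reactants: 22 4-(ArCH2)-3,5-diethoxy-6,6-dimethylcyclohexa-2,4-dien-1-one
Product: 24 2-(ArCH2)-3,5-dihydroxy-4,4-dimethylcyclohexa-2,5-dien-1-one, via mono(ethyl enol ether) 23 (not isolated)
Conditions: 2 M aq. HCl, THF, 45 °C
Reagents that add atoms: water, O
Why: Acid-catalysed hydrolysis of the two vinylogous-ester enol ethers (addition of water, loss of ethanol) gives the enolised 1,3,5-trione, while aryl benzyl and methyl ethers are stable to dilute aqueous acid.

Step 11
Reactants: 24 2-(ArCH2)-3,5-dihydroxy-4,4-dimethylcyclohexa-2,5-dien-1-one; 25 acetyl chloride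
Product: 27 2-acetyl-6-(ArCH2)-3,5-dihydroxy-4,4-dimethylcyclohexa-2,5-dien-1-one, via enol acetate 26 (not isolated)
Conditions: 25 (1.05 equiv), Et3N, CH2Cl2, 0 °C; then DMAP (0.5 equiv), rt; dil. HCl work-up
Reagents that add atoms: none
Why: O-acylation followed by DMAP-mediated O-to-C acyl migration, the standard entry to 2-acyl cyclic 1,3-diones; acyl transfer is reversible and should settle at ring B C6, the only carbon where the acetyl group ends in a chelated, enolised triketone, while the ring A ketone is not acidic enough to take part.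

Step 12
Reactants: 27 2-acetyl-6-(ArCH2)-3,5-dihydroxy-4,4-dimethylcyclohexa-2,5-dien-1-one
Product: 29 2-acetyl-6-[(3-butanoyl-2,4-dihydroxy-6-methoxy-5-methylphenyl)methyl]-3,5-dihydroxy-4,4-dimethylcyclohexa-2,5-dien-1-one (target), via mono-benzyl ether 28 (not isolated)
Conditions: H2 (1 atm), Pd/C (10 wt% Pd), EtOAc, rt
Reagents that add atoms: none
Why: Hydrogenolysis of the two aryl benzyl ethers over Pd/C under neutral conditions, which should leave the enolised triketone, the aryl ketone, the methyl ether and the base-sensitive methylene bridge untouched.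

Compound list
1 | 2-methylphloroglucinol (2-methylbenzene-1,3,5-triol) | Cc1c(O)cc(O)cc1O | starting material
2 | butyryl chloride | CCCC(=O)Cl | starting material
3 | 1-(2,4,6-trihydroxy-3-methylphenyl)butan-1-one | CCCC(=O)c1c(O)c(C)c(O)cc1O | intermediate
4 | 1-(2,6-dihydroxy-4-methoxy-3-methylphenyl)butan-1-one (ring A monomer) | CCCC(=O)c1c(O)c(C)c(OC)cc1O | intermediate
5 | benzyl bromide | BrCc1ccccc1 | starting material
6 | 1-[6-(benzyloxy)-2-hydroxy-4-methoxy-3-methylphenyl]butan-1-one (mono-benzyl ether, drawn as the less hindered isomer; not isolated) | CCCC(=O)c1c(O)c(C)c(OC)cc1OCc1ccccc1 | intermediate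
7 | 1-[2,6-bis(benzyloxy)-4-methoxy-3-methylphenyl]butan-1-one | CCCC(=O)c1c(OCc2ccccc2)c(C)c(OC)cc1OCc1ccccc1 | intermediate
8 | N-{[2,4-bis(benzyloxy)-3-butanoyl-6-methoxy-5-methylphenyl]methylidene}-N-methylmethanaminium chloride (not isolated) | CCCC(=O)c1c(OCc2ccccc2)c(C)c(OC)c(C=[N+](C)C)c1OCc1ccccc1.[Cl-] | intermediate
9 | 2,4-bis(benzyloxy)-3-butanoyl-6-methoxy-5-methylbenzaldehyde | CCCC(=O)c1c(OCc2ccccc2)c(C)c(OC)c(C=O)c1OCc1ccccc1 | intermediate
10 | 1-[2,6-bis(benzyloxy)-3-(hydroxymethyl)-4-methoxy-5-methylphenyl]butan-1-one | CCCC(=O)c1c(OCc2ccccc2)c(C)c(OC)c(CO)c1OCc1ccccc1 | intermediate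
11 | 1-[2,6-bis(benzyloxy)-3-(bromomethyl)-4-methoxy-5-methylphenyl]butan-1-one | CCCC(=O)c1c(OCc2ccccc2)c(C)c(OC)c(CBr)c1OCc1ccccc1 | intermediate
12 | ethoxyacetylene (ethoxyethyne) | C#COCC | starting material
13 | lithium ethoxyacetylide (not isolated) | [Li]C#COCC | intermediate
14 | (ethoxyethynyl)zinc bromide (not isolated) | CCOC#C[Zn]Br | intermediate
15 | 1-[2,6-bis(benzyloxy)-3-(3-ethoxyprop-2-yn-1-yl)-4-methoxy-5-methylphenyl]butan-1-one (ynol ether) | CCCC(=O)c1c(OCc2ccccc2)c(C)c(OC)c(CC#COCC)c1OCc1ccccc1 | intermediate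
16 | isobutyryl chloride (2-methylpropanoyl chloride) | CC(C)C(=O)Cl | starting material
17 | dimethylketene (not isolated) | CC(C)=C=O | intermediate
18 | 2-(ArCH2)-3-ethoxy-4,4-dimethylcyclobut-2-en-1-one (key-step precursor) | CCCC(=O)c1c(OCc2ccccc2)c(C)c(OC)c(CC3=C(OCC)C(C)(C)C3=O)c1OCc1ccccc1 | intermediate
19 | 2-(ArCH2)-3-ethoxy-4-methylpenta-1,3-dien-1-one (vinylketene; not isolated) | CCCC(=O)c1c(OCc2ccccc2)c(C)c(OC)c(CC(=C=O)C(OCC)=C(C)C)c1OCc1ccccc1 | intermediate
20 | 4-(ArCH2)-3-ethoxy-4-(1-ethoxy-2-methylprop-1-en-1-yl)cyclobut-2-en-1-one (racemic; not isolated) | CCCC(=O)c1c(OCc2ccccc2)c(C)c(OC)c(CC3(C(OCC)=C(C)C)C(OCC)=CC3=O)c1OCc1ccccc1 | intermediate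
21 | (3E)-4-(ArCH2)-3,5-diethoxy-6-methylhepta-1,3,5-trien-1-one (dienylketene, ketenyl and isobutenyl groups cis; not isolated) | CCCC(=O)c1c(OCc2ccccc2)c(C)c(OC)c(C/C(C(OCC)=C(C)C)=C(OCC)/C=C=O)c1OCc1ccccc1 | intermediate
22 | 4-(ArCH2)-3,5-diethoxy-6,6-dimethylcyclohexa-2,4-dien-1-one (key-step product) | CCCC(=O)c1c(OCc2ccccc2)c(C)c(OC)c(CC3=C(OCC)C(C)(C)C(=O)C=C3OCC)c1OCc1ccccc1 | intermediate
23 | 2-(ArCH2)-3-ethoxy-5-hydroxy-4,4-dimethylcyclohexa-2,5-dien-1-one (half-hydrolysed; not isolated) | CCCC(=O)c1c(OCc2ccccc2)c(C)c(OC)c(CC3=C(OCC)C(C)(C)C(O)=CC3=O)c1OCc1ccccc1 | intermediate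
24 | 2-(ArCH2)-3,5-dihydroxy-4,4-dimethylcyclohexa-2,5-dien-1-one (enol form of the 1,3,5-trione) | CCCC(=O)c1c(OCc2ccccc2)c(C)c(OC)c(CC3=C(O)C(C)(C)C(O)=CC3=O)c1OCc1ccccc1 | intermediate
25 | acetyl chloride | CC(=O)Cl | starting material
26 | 5-acetoxy-2-(ArCH2)-3-hydroxy-4,4-dimethylcyclohexa-2,5-dien-1-one (enol acetate, one of the convergent O-acetyl isomers; not isolated) | CCCC(=O)c1c(OCc2ccccc2)c(C)c(OC)c(CC3=C(O)C(C)(C)C(OC(C)=O)=CC3=O)c1OCc1ccccc1 | intermediate
27 | 2-acetyl-6-(ArCH2)-3,5-dihydroxy-4,4-dimethylcyclohexa-2,5-dien-1-one (dibenzyl ether of the target) | CCCC(=O)c1c(OCc2ccccc2)c(C)c(OC)c(CC3=C(O)C(C)(C)C(O)=C(C(C)=O)C3=O)c1OCc1ccccc1 | intermediate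
28 | mono-benzyl ether of the target (benzyl kept on the ring A oxygen next to the methyl group; not isolated) | CCCC(=O)c1c(OCc2ccccc2)c(C)c(OC)c(CC3=C(O)C(C)(C)C(O)=C(C(C)=O)C3=O)c1O | intermediate
29 | 2-acetyl-6-[(3-butanoyl-2,4-dihydroxy-6-methoxy-5-methylphenyl)methyl]-3,5-dihydroxy-4,4-dimethylcyclohexa-2,5-dien-1-one | CCCC(=O)c1c(O)c(C)c(OC)c(CC2=C(O)C(C)(C)C(O)=C(C(C)=O)C2=O)c1O | target

Total step count: 12. Longest linear sequence: 12 steps (1 to 29); compounds 2, 5, 12, 16 and 25 enter as purchased reagents.

Steps most likely to fail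

Step 9. The donor-substituted cyclobutenone may open too slowly at temperatures that ethoxyacetylene tolerates. The vinylketene may also be lost by dimerisation or by a 1,5-hydrogen shift from a methyl group before the alkyne traps it, and the alkyne itself may lose ethylene on prolonged heating. The fallback gives up the annulation and joins the halves at the bridge carbon; it sets out from alcohol 10 and comes back at 27. Commercial 2,4,6-trihydroxyacetophenone is C,C-dimethylated (MeI, NaOMe, MeOH) to 2-acetyl-3,5-dihydroxy-4,4-dimethylcyclohexa-2,5-dien-1-one F1. F1 is then C-benzylated at its single free ring carbon by 10 under Brønsted acid catalysis (TsOH·H2O cat., CH2Cl2, rt), the stabilised trialkoxybenzyl cation being captured by the enol. This should give 27 directly, and step 12 completes the synthesis.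

Step 7. The ynol ether may be hydrated or protonated during coupling or isolation, and the electron-rich benzylic bromide may homocouple or solvolyse faster than it cross-couples. The fallback reverses the polarity and avoids the ynol ether; it sets out from 11 and comes back at 18, bypassing steps 7 and 8. Zinc insertion into 11 (Zn dust, LiCl, THF, rt) should give the ketone-tolerant benzylic reagent {[2,4-bis(benzyloxy)-3-butanoyl-6-methoxy-5-methylphenyl]methyl}zinc bromide F2. Separately, 12 and 16 with Et3N give 3-ethoxy-4,4-dimethylcyclobut-2-en-1-one F3, which NBS in CH2Cl2 brominates at the alpha carbon of the vinylogous ester to 2-bromo-3-ethoxy-4,4-dimethylcyclobut-2-en-1-one F4. Negishi coupling of F2 with F4 (Pd(PPh3)4, zerovalent palladium, THF, 50 °C) should give 18.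

Step 8. Dimerisation of dimethylketene, or acylation and protonation of the acid-sensitive ynol ether, may outrun the cycloaddition. The fallback exchanges the roles of the two partners; it sets out from 15 and comes back at 24. Ynol ether 15 is heated in toluene at 90 °C with the simple cyclobutenone F3 (prepared as described for the step 7 fallback). F3 opens to an ethoxy vinylketene, the ArCH2-bearing alkyne carbon bonds to the ketene carbonyl carbon, and a second opening and 6-pi closure should give the regioisomeric 2-(ArCH2)-3,5-diethoxy-6,6-dimethylcyclohexa-2,4-dien-1-one F5. Hydrolysis as in step 10 (aq. HCl, THF) should convert F5 into the same trione 24, because the three oxygens of ring B become equivalent at the trione stage.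

Further compounds
F1 | step 9 | 2-acetyl-3,5-dihydroxy-4,4-dimethylcyclohexa-2,5-dien-1-one | CC(=O)C1=C(O)C(C)(C)C(O)=CC1=O
F2 | step 7 | {[2,4-bis(benzyloxy)-3-butanoyl-6-methoxy-5-methylphenyl]methyl}zinc bromide | CCCC(=O)c1c(OCc2ccccc2)c(C)c(OC)c(C[Zn]Br)c1OCc1ccccc1
F3 | step 7 | 3-ethoxy-4,4-dimethylcyclobut-2-en-1-one | CCOC1=CC(=O)C1(C)C
F4 | step 7 | 2-bromo-3-ethoxy-4,4-dimethylcyclobut-2-en-1-one | CCOC1=C(Br)C(=O)C1(C)C
F5 | step 8 | 2-(ArCH2)-3,5-diethoxy-6,6-dimethylcyclohexa-2,4-dien-1-one | CCCC(=O)c1c(OCc2ccccc2)c(C)c(OC)c(CC3=C(OCC)C=C(OCC)C(C)(C)C3=O)c1OCc1ccccc1
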